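**Plan**

1. Ring locants used throughout: C1 (angelate carbinol), C2, C3=C4(CH3) (Z), C5, C6, C7 (isopropyl), C8 (acetate carbinol), C9=C10(CH3) (E). The retrosynthesis cuts the two ester C–O bonds, reads the isopropyl group as a reduced isopropenyl group, then cuts ring bond C7–C8, then chain bond C1–C2.
2. Enabling feature: C8 is a carbinol flanked by the C9=C10 alkene and by C7, which carries a C3 branch. This is a homoallylic alcohol retron, and opening C7–C8 leaves a (2E,6Z)-farnesal chain. C7–C8 is also the bond made in germacrane biosynthesis (farnesyl C10 to C1).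
3. Forward: a nerol-derived nerylbarium reagent adds to a prenol-derived C5 enal to give the C15 chain. The terminal E-methyl group is turned into CH2SnBu3, an activating group that is expelled in the ring closure itself. The ten-membered ring, the only ring, is closed last by an intramolecular Lewis-acid SE2′ allylstannane–enal addition. Hydrogenation, acetylation, desilylation and angeloylation finish the route.
4. Stereochemistry: C1 comes from a Sharpless kinetic resolution. C7 and C8 both arise in the ring closure, with the face chosen by the C1 silyloxy group and the syn relationship by the open transition state. The Z alkene comes from nerol, the E alkene from the SeO2-made enal, and the angelate geometry from angelic acid.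

Key step: step 11

Remark: open-chain compounds carry dodecatriene (farnesane) locants. Chain C1 becomes ring C8, chain C4 becomes ring C1, chain C10 becomes ring C7, and chain C11/C12 become the isopropenyl group.

Step 1
Reactants: 1 prenol (3-methylbut-2-en-1-ol)
Product: 2 tert-butyldimethyl[(3-methylbut-2-en-1-yl)oxy]silane
Conditions: TBSCl, imidazole, DMF, 0 °C to rt
Reagents that add atoms: tert-butyldimethylsilyl chloride, CC(C)(C)[Si](C)(C)Cl
Why: Standard silyl ether formation on a primary allylic alcohol; no stereocentre is involved.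

Step 2
Reactants: 2 prenyl silyl ether
Product: 4 (E)-4-[(tert-butyldimethylsilyl)oxy]-2-methylbut-2-enal, via allylic alcohol 3 (not isolated)
Conditions: SeO2 (cat.), t-BuOOH, salicylic acid (cat.), CH2Cl2, 0 °C to rt; then MnO2, CH2Cl2, rt
Reagents that add atoms: selenium dioxide, O=[Se]=O; tert-butyl hydroperoxide, CC(C)(C)OO (terminal oxidant that re-forms SeO2)
Why: Riley allylic oxidation (ene reaction, then 2,3-shift) attacks the methyl group trans to the CH2OSi chain and so fixes the E geometry, and MnO2 should take the allylic alcohol on to the enal without touching the silyl ether.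

Step 3
Reactants: 5 nerol ((Z)-3,7-dimethylocta-2,6-dien-1-ol)
Product: 6 neryl chloride ((Z)-1-chloro-3,7-dimethylocta-2,6-diene)
Conditions: N-chlorosuccinimide, Me2S, CH2Cl2, −40 °C to 0 °C
Reagents that add atoms: N-chlorosuccinimide, ClN1C(=O)CCC1=O
Why: Corey–Kim chlorination replaces the activated primary allylic oxygen by chloride in an SN2 step, without allylic transposition and with the Z alkene retained.

Step 4
Reactants: 6 neryl chloride; 4 C5 enal
Product: 8 racemic (2E,6Z)-1-[(tert-butyldimethylsilyl)oxy]-3,7,11-trimethyldodeca-2,6,10-trien-4-ol, via nerylbarium chloride 7 (not isolated)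
Conditions: BaI2, Li(C12H10) (lithium biphenylide, 2 equiv), THF, rt; then 6, −78 °C; then 4, −78 °C
Reagents that add atoms: none
Why: Carbonyl allylation with a preformed allylbarium reagent, which at −78 °C should keep its Z geometry and react at the unsubstituted α-carbon in a 1,2-addition to the enal; the C4 carbinol forms racemic and is resolved in step 5.

Step 5
Reactants: 8 racemic allylic alcohol
Product: 9 (4S,2E,6Z)-1-[(tert-butyldimethylsilyl)oxy]-3,7,11-trimethyldodeca-2,6,10-trien-4-ol
Conditions: Ti(OiPr)4 (cat.), D-(−)-diisopropyl tartrate (cat.), t-BuOOH (0.6 equiv), 4 Å molecular sieves, CH2Cl2, −20 °C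
Reagents that add atoms: none
Why: Sharpless kinetic resolution: with the D-tartrate catalyst the 4R enantiomer of this E-configured secondary allylic alcohol should be epoxidised fast, leaving the 4S enantiomer, which is separated from the epoxy alcohol.

Step 6
Reactants: 9 (4S)-alcohol
Product: 10 (4S,2E,6Z)-1-(tert-butyldimethylsilyloxy)-4-(tert-butyldiphenylsilyloxy)-3,7,11-trimethyldodeca-2,6,10-triene
Conditions: TBDPSCl, imidazole, DMAP (cat.), DMF, rt to 40 °C
Reagents that add atoms: tert-butyldiphenylsilyl chloride, CC(C)(C)[Si](Cl)(c1ccccc1)c1ccccc1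
Why: Silyl ether formation at the secondary allylic alcohol; the O–H bond alone reacts, so C4 keeps its configuration, and the bulkier silyl group allows the primary one to be removed selectively later.

Step 7
Reactants: 10 bis-silyl ether
Product: 11 (4S,2E,6Z,10E)-1-(tert-butyldimethylsilyloxy)-4-(tert-butyldiphenylsilyloxy)-3,7,11-trimethyldodeca-2,6,10-trien-12-ol
Conditions: SeO2 (cat.), t-BuOOH, salicylic acid (cat.), CH2Cl2, 0 °C to rt, stopped at partial conversion
Reagents that add atoms: selenium dioxide, O=[Se]=O; tert-butyl hydroperoxide, CC(C)(C)OO (terminal oxidant that re-forms SeO2)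
Why: Riley oxidation of the terminal E-methyl group of a polyprenyl chain; the C2=C3 alkene is deactivated by two allylic silyloxy groups and the C6=C7 alkene is shielded by the neighbouring tert-butyldiphenylsilyloxy group, so the terminal alkene should react first.

Step 8
Reactants: 11 terminal allylic alcohol
Product: 13 (4S,2E,6Z,10E)-1-(tert-butyldimethylsilyloxy)-4-(tert-butyldiphenylsilyloxy)-3,7,11-trimethyl-12-(tributylstannyl)dodeca-2,6,10-triene, via allylic mesylate 12 (not isolated)
Conditions: MsCl, Et3N, THF, −40 °C; then Bu3SnLi (from Bu3SnH and LiN(iPr)2), THF, −78 °C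
Reagents that add atoms: tributylstannyllithium, [Li][Sn](CCCC)(CCCC)CCCC
Why: SN2 displacement of a primary allylic sulfonate by the soft stannyl anion should give the primary E-allylstannane; both silyl ethers are inert to the reagent.

Step 9
Reactants: 13 allylstannane
Product: 14 (4S,2E,6Z,10E)-4-(tert-butyldiphenylsilyloxy)-3,7,11-trimethyl-12-(tributylstannyl)dodeca-2,6,10-trien-1-ol
Conditions: Bu4NF (1.05 equiv), THF, 0 °C
Reagents that add atoms: none
Why: Fluoride cleaves the unhindered primary tert-butyldimethylsilyl ether much faster than the hindered secondary tert-butyldiphenylsilyl ether, and the allylstannane is stable to fluoride.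

Step 10
Reactants: 14 allylic alcohol
Product: 15 (4S,2E,6Z,10E)-4-(tert-butyldiphenylsilyloxy)-3,7,11-trimethyl-12-(tributylstannyl)dodeca-2,6,10-trienal
Conditions: MnO2, CH2Cl2, rt
Reagents that add atoms: none
Why: Chemoselective oxidation of a primary allylic alcohol to the E-enal under neutral heterogeneous conditions that should spare the acid-sensitive allylstannane.

Step 11
Reactants: 15 stannyl enal
Product: 16 (1S,7S,8S,3Z,9E)-1-(tert-butyldiphenylsilyloxy)-4,10-dimethyl-7-(prop-1-en-2-yl)cyclodeca-3,9-dien-8-ol
Conditions: BF3·OEt2 (1.2 equiv), CH2Cl2, −78 °C, slow addition of 15 (final 0.002 M); aqueous NaHCO3 quench at −78 °C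
Reagents that add atoms: none
Why: BF3 binds the aldehyde oxygen of the s-trans enal and the electron-rich C10=C11 π bond of the allylstannane (ring C7) adds to the carbonyl carbon (ring C8) in an intramolecular SE2′ step, the β-stannyl cation then losing Bu3Sn+ to leave the isopropenyl group, which copies the farnesyl C10-to-C1 union of germacrane biosynthesis with tin in the place of the proton that the enzyme removes. The closest known reaction type is the Lewis-acid-promoted macrocyclisation of allylstannanes onto conjugated aldehydes to ten-membered carbocyclic homoallylic alcohols (Hosomi–Sakurai/Keck-type allylation through an open transition state). The ring closes in the 10-exo-trig mode under high dilution, and the E geometry of the enal both rules out smaller rings through the C3=C4 alkene and forces ring atoms C2 and C7 onto the same face of the enal plane. C8 is controlled by C1: allylic 1,2-strain with the C10 methyl turns C1–H toward that methyl and the silyloxy group into the enal plane, so C2, and with it the attacking C7, lies on the face that gives the 8S centre of 16 (8R in the target, where the priorities change). C7 is controlled by the open synclinal transition state, in which C6 lies anti to the carbonyl oxygen beneath the alkene and the stannylmethyl-bearing carbon turns away from the BF3 group (held syn to the aldehyde hydrogen), giving the syn relationship of the C6 chain and the C8 oxygen. The step needs γ-regioselectivity (SE2′ preference of allylstannanes), 1,2-addition (the enal β-carbon is fully substituted), and face and syn selectivity (C1 silyloxy group and open transition state).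

Step 12
Reactants: 16 isopropenyl ring alcohol
Product: 17 (1S,7S,8R,3Z,9E)-1-(tert-butyldiphenylsilyloxy)-7-isopropyl-4,10-dimethylcyclodeca-3,9-dien-8-ol
Conditions: H2 (1 atm), RhCl(PPh3)3 (cat.), benzene, rt
Reagents that add atoms: none
Why: Homogeneous hydrogenation with RhCl(PPh3)3 should reduce the 1,1-disubstituted exocyclic alkene and leave the two trisubstituted ring alkenes; no stereocentre is formed or touched.

Step 13
Reactants: 17 ring alcohol
Product: 18 (1S,7S,8R,3Z,9E)-1-(tert-butyldiphenylsilyloxy)-7-isopropyl-4,10-dimethylcyclodeca-3,9-dien-8-yl acetate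
Conditions: Ac2O, pyridine, DMAP (cat.), CH2Cl2, rt
Reagents that add atoms: acetic anhydride, CC(=O)OC(C)=O
Why: Acylation of the only free hydroxyl group; the C8–O bond is not broken, so the configuration is retained.

Step 14
Reactants: 18 silyl ether acetate
Product: 19 (1S,7S,8R,3Z,9E)-8-acetoxy-7-isopropyl-4,10-dimethylcyclodeca-3,9-dien-1-ol
Conditions: Bu4NF, AcOH (1:1), THF, rt to 40 °C
Reagents that add atoms: none
Why: Fluoride desilylation buffered with acetic acid should free the C1 alcohol without cleaving the acetate and without the acid that would provoke transannular cyclisation of the diene.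

Step 15
Reactants: 19 ring alcohol; 20 angelic acid ((Z)-2-methylbut-2-enoic acid)
Product: 22 (1S,7S,8R,3Z,9E)-8-acetoxy-7-isopropyl-4,10-dimethylcyclodeca-3,9-dien-1-yl (Z)-2-methylbut-2-enoate, via mixed anhydride 21 (not isolated)
Conditions: 20, 2,4,6-trichlorobenzoyl chloride, Et3N, toluene, rt; then 19, toluene, 75 °C
Reagents that add atoms: none
Why: Yamaguchi-type mixed-anhydride esterification run without a nucleophilic amine catalyst, the established way to acylate hindered alcohols with angelic acid without Z-to-E isomerisation to the tiglate; only the O–H bond reacts, so C1 keeps its configuration.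

**Compound list**

1 | prenol (3-methylbut-2-en-1-ol) | CC(C)=CCO | starting material
2 | tert-butyldimethyl[(3-methylbut-2-en-1-yl)oxy]silane | CC(C)=CCO[Si](C)(C)C(C)(C)C | intermediate
3 | (E)-4-[(tert-butyldimethylsilyl)oxy]-2-methylbut-2-en-1-ol | OC/C(C)=C/CO[Si](C)(C)C(C)(C)C | intermediate (not isolated)
4 | (E)-4-[(tert-butyldimethylsilyl)oxy]-2-methylbut-2-enal | O=C/C(C)=C/CO[Si](C)(C)C(C)(C)C | intermediate
5 | nerol ((Z)-3,7-dimethylocta-2,6-dien-1-ol) | CC(C)=CCC/C(C)=C\CO | starting material
6 | neryl chloride ((Z)-1-chloro-3,7-dimethylocta-2,6-diene) | CC(C)=CCC/C(C)=C\CCl | intermediate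
7 | nerylbarium chloride | CC(C)=CCC/C(C)=C\C[Ba]Cl | intermediate (not isolated)
8 | racemic (2E,6Z)-1-[(tert-butyldimethylsilyl)oxy]-3,7,11-trimethyldodeca-2,6,10-trien-4-ol | CC(C)=CCC/C(C)=C\CC(O)/C(C)=C/CO[Si](C)(C)C(C)(C)C | intermediate
9 | (4S,2E,6Z)-1-[(tert-butyldimethylsilyl)oxy]-3,7,11-trimethyldodeca-2,6,10-trien-4-ol | CC(C)=CCC/C(C)=C\C[C@H](O)/C(C)=C/CO[Si](C)(C)C(C)(C)C | intermediate
10 | (4S,2E,6Z)-1-(tert-butyldimethylsilyloxy)-4-(tert-butyldiphenylsilyloxy)-3,7,11-trimethyldodeca-2,6,10-triene | CC(C)=CCC/C(C)=C\C[C@H](O[Si](c1ccccc1)(c1ccccc1)C(C)(C)C)/C(C)=C/CO[Si](C)(C)C(C)(C)C | intermediate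
11 | (4S,2E,6Z,10E)-1-(tert-butyldimethylsilyloxy)-4-(tert-butyldiphenylsilyloxy)-3,7,11-trimethyldodeca-2,6,10-trien-12-ol | OC/C(C)=C/CC/C(C)=C\C[C@H](O[Si](c1ccccc1)(c1ccccc1)C(C)(C)C)/C(C)=C/CO[Si](C)(C)C(C)(C)C | intermediate
12 | methanesulfonate of 11 (at the C12 oxygen) | CS(=O)(=O)OC/C(C)=C/CC/C(C)=C\C[C@H](O[Si](c1ccccc1)(c1ccccc1)C(C)(C)C)/C(C)=C/CO[Si](C)(C)C(C)(C)C | intermediate (not isolated)
13 | (4S,2E,6Z,10E)-1-(tert-butyldimethylsilyloxy)-4-(tert-butyldiphenylsilyloxy)-3,7,11-trimethyl-12-(tributylstannyl)dodeca-2,6,10-triene | CCCC[Sn](CCCC)(CCCC)C/C(C)=C/CC/C(C)=C\C[C@H](O[Si](c1ccccc1)(c1ccccc1)C(C)(C)C)/C(C)=C/CO[Si](C)(C)C(C)(C)C | intermediate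
14 | (4S,2E,6Z,10E)-4-(tert-butyldiphenylsilyloxy)-3,7,11-trimethyl-12-(tributylstannyl)dodeca-2,6,10-trien-1-ol | CCCC[Sn](CCCC)(CCCC)C/C(C)=C/CC/C(C)=C\C[C@H](O[Si](c1ccccc1)(c1ccccc1)C(C)(C)C)/C(C)=C/CO | intermediate
15 | (4S,2E,6Z,10E)-4-(tert-butyldiphenylsilyloxy)-3,7,11-trimethyl-12-(tributylstannyl)dodeca-2,6,10-trienal | CCCC[Sn](CCCC)(CCCC)C/C(C)=C/CC/C(C)=C\C[C@H](O[Si](c1ccccc1)(c1ccccc1)C(C)(C)C)/C(C)=C/C=O | intermediate
16 | (1S,7S,8S,3Z,9E)-1-(tert-butyldiphenylsilyloxy)-4,10-dimethyl-7-(prop-1-en-2-yl)cyclodeca-3,9-dien-8-ol | CC(C)(C)[Si](c1ccccc1)(c1ccccc1)O[C@H]1C/C=C(/C)CC[C@@H](C(C)=C)[C@@H](O)/C=C/1C | intermediate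
17 | (1S,7S,8R,3Z,9E)-1-(tert-butyldiphenylsilyloxy)-7-isopropyl-4,10-dimethylcyclodeca-3,9-dien-8-ol | CC(C)(C)[Si](c1ccccc1)(c1ccccc1)O[C@H]1C/C=C(/C)CC[C@@H](C(C)C)[C@@H](O)/C=C/1C | intermediate
18 | (1S,7S,8R,3Z,9E)-1-(tert-butyldiphenylsilyloxy)-7-isopropyl-4,10-dimethylcyclodeca-3,9-dien-8-yl acetate | CC(C)(C)[Si](c1ccccc1)(c1ccccc1)O[C@H]1C/C=C(/C)CC[C@@H](C(C)C)[C@@H](OC(C)=O)/C=C/1C | intermediate
19 | (1S,7S,8R,3Z,9E)-8-acetoxy-7-isopropyl-4,10-dimethylcyclodeca-3,9-dien-1-ol | O[C@H]1C/C=C(/C)CC[C@@H](C(C)C)[C@@H](OC(C)=O)/C=C/1C | intermediate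
20 | angelic acid ((Z)-2-methylbut-2-enoic acid) | C/C=C(/C)C(=O)O | starting material
21 | angelic 2,4,6-trichlorobenzoic anhydride | C/C=C(/C)C(=O)OC(=O)c1c(Cl)cc(Cl)cc1Cl | intermediate (not isolated)
22 | (1S,7S,8R,3Z,9E)-8-acetoxy-7-isopropyl-4,10-dimethylcyclodeca-3,9-dien-1-yl (Z)-2-methylbut-2-enoate | C/C=C(/C)C(=O)O[C@H]1C/C=C(/C)CC[C@@H](C(C)C)[C@@H](OC(C)=O)/C=C/1C | target

**Step count and risks**

Total steps: 15. Longest linear sequence: 14 (steps 1, 2 and 4 to 15, from prenol).

Steps most likely to fail:

1. Step 11. Intermolecular allylation may outrun ring closure and give oligomers, adventitious acid may cause protodestannylation, the boron alkoxide may undergo acid-triggered transannular cyclisation, or the open transition state may give too little face or syn selectivity. The fallback reverses the polarity and uses neither tin nor a Lewis acid. It sets out from 11 through its mesylate 12, formed as in step 8. LiCl in DMF should give the allylic chloride F1. Bu4NF at 0 °C should remove the primary silyl group to give the chloro alcohol F2, and MnO2 should give the chloro enal F3. Pd(PPh3)4 (cat., zerovalent palladium) with Et2Zn in THF under high dilution should turn the allylic chloride into an allylzinc species that closes onto the aldehyde, a closure known for ten-membered germacrane rings. The fallback comes back to the route at 16. Because the bond then forms through a closed six-membered transition state, the C7 configuration would be set by the macrocycle and not by the open-transition-state argument, so the product would be assigned before it is carried on.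

2. Step 7. Oxidation may also occur at the allylic positions of the internal C6=C7 alkene, the new alcohol may be over-oxidised, or conversion may stall. The fallback functionalises the terminal alkene by electrophilic addition instead of an ene oxidation. It sets out from 10. N-Bromosuccinimide in aqueous THF, which favours the terminal alkene of polyprenyl chains, should give the terminal bromohydrin F4 (both C10 epimers). K2CO3 in MeOH should close it to the terminal epoxide F5. Al(OiPr)3 in hot toluene should isomerise the epoxide to the secondary allylic alcohol F6. ClCO2Me and pyridine should give the methyl carbonate F7. Pd(PPh3)4 (cat.) with Bu3SnAlEt2 should then place tin at the less substituted allyl terminus. The fallback comes back to the route at 13; the C10 stereocentre of F4 to F7 disappears there.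

3. Step 4. The allylbarium reagent may attack through its γ-carbon, may lose its Z geometry if the temperature rises, or may undergo Wurtz coupling. The fallback forms the same bond with the polarity reversed and sets the carbinol by reduction. It sets out from 4. Propane-1,3-dithiol with Zn(OTf)2 (cat.) should give the dithiane F8. Deprotonation with n-BuLi and alkylation with 6 (SN2 at the primary allylic chloride, Z retained) should give the alkylated dithiane F9. MeI and CaCO3 in aqueous MeCN should unmask the enone F10. Corey–Bakshi–Shibata reduction with the (R)-2-methyl-oxazaborolidine and catecholborane at −78 °C, in which the 2-methylalkenyl group acts as the large substituent, should give the 4S alcohol. The fallback comes back to the route at 9, so step 5 is not needed.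

**Further compounds**

F1 | step 11 | (4S,2E,6Z,10E)-1-(tert-butyldimethylsilyloxy)-4-(tert-butyldiphenylsilyloxy)-12-chloro-3,7,11-trimethyldodeca-2,6,10-triene | ClC/C(C)=C/CC/C(C)=C\C[C@H](O[Si](c1ccccc1)(c1ccccc1)C(C)(C)C)/C(C)=C/CO[Si](C)(C)C(C)(C)C
F2 | step 11 | (4S,2E,6Z,10E)-4-(tert-butyldiphenylsilyloxy)-12-chloro-3,7,11-trimethyldodeca-2,6,10-trien-1-ol | ClC/C(C)=C/CC/C(C)=C\C[C@H](O[Si](c1ccccc1)(c1ccccc1)C(C)(C)C)/C(C)=C/CO
F3 | step 11 | (4S,2E,6Z,10E)-4-(tert-butyldiphenylsilyloxy)-12-chloro-3,7,11-trimethyldodeca-2,6,10-trienal | ClC/C(C)=C/CC/C(C)=C\C[C@H](O[Si](c1ccccc1)(c1ccccc1)C(C)(C)C)/C(C)=C/C=O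
F4 | step 7 | (4S,2E,6Z)-10-bromo-1-(tert-butyldimethylsilyloxy)-4-(tert-butyldiphenylsilyloxy)-3,7,11-trimethyldodeca-2,6-dien-11-ol (both C10 epimers) | CC(C)(O)C(Br)CC/C(C)=C\C[C@H](O[Si](c1ccccc1)(c1ccccc1)C(C)(C)C)/C(C)=C/CO[Si](C)(C)C(C)(C)C
F5 | step 7 | (4S,2E,6Z)-1-(tert-butyldimethylsilyloxy)-4-(tert-butyldiphenylsilyloxy)-10,11-epoxy-3,7,11-trimethyldodeca-2,6-diene (both C10 epimers) | CC1(C)OC1CC/C(C)=C\C[C@H](O[Si](c1ccccc1)(c1ccccc1)C(C)(C)C)/C(C)=C/CO[Si](C)(C)C(C)(C)C
F6 | step 7 | (4S,2E,6Z)-1-(tert-butyldimethylsilyloxy)-4-(tert-butyldiphenylsilyloxy)-3,7,11-trimethyldodeca-2,6,11-trien-10-ol (both C10 epimers) | C=C(C)C(O)CC/C(C)=C\C[C@H](O[Si](c1ccccc1)(c1ccccc1)C(C)(C)C)/C(C)=C/CO[Si](C)(C)C(C)(C)C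
F7 | step 7 | methyl carbonate of F6 | C=C(C)C(OC(=O)OC)CC/C(C)=C\C[C@H](O[Si](c1ccccc1)(c1ccccc1)C(C)(C)C)/C(C)=C/CO[Si](C)(C)C(C)(C)C
F8 | step 4 | 2-[(E)-4-(tert-butyldimethylsilyloxy)but-2-en-2-yl]-1,3-dithiane | S1CCCSC1/C(C)=C/CO[Si](C)(C)C(C)(C)C
F9 | step 4 | 2-[(E)-4-(tert-butyldimethylsilyloxy)but-2-en-2-yl]-2-[(Z)-3,7-dimethylocta-2,6-dien-1-yl]-1,3-dithiane | CC(C)=CCC/C(C)=C\CC1(SCCCS1)/C(C)=C/CO[Si](C)(C)C(C)(C)C
F10 | step 4 | (2E,6Z)-1-(tert-butyldimethylsilyloxy)-3,7,11-trimethyldodeca-2,6,10-trien-4-one | CC(C)=CCC/C(C)=C\CC(=O)/C(C)=C/CO[Si](C)(C)C(C)(C)C
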